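# Proposed synthesis of CNP0347302.1 (compound 44) by Birch reduction of a tetralin and ozonolytic opening to the ten-membered ring

Atom numbers C1–C15 are those of 44 (ring C1=C2–C3=C4–C5–C6–C7–C8–C9–C10; C11–C13 lactone carbons on C7, lactone oxygen on C8, C14 methyl on C10, C15 on C4) and are kept for every intermediate.

## Analysis of the target

Compound 44 is a cyclodeca-1,3-diene with both ring double bonds cis (C1=C2, C3=C4). It is trans-fused at C7–C8 to an α-methylene-γ-butyrolactone (C11, C12, exocyclic C13; ring oxygen on C8). C4 carries an acetoxymethyl group (C15), C10 a methyl group (C14), and C6 the ester of (S)-2,3-dihydroxy-2-methylpropanoic acid. The four ring stereocentres are 6R,7R,8S,10S: the C6–O and C8–O bonds lie on one face of the ring, the C7–C11 bond and the C10 methyl on the other. C6, C7 and C8 therefore form a contiguous triad with both neighbouring pairs trans, and C10 is 1,3 to C8 and 1,4 to C7; the fifth stereocentre is the quaternary carbinol of the acyl group. The sensitive groups are the exocyclic methylene lactone (a Michael acceptor), the primary allylic acetate (ionised by acid and by zerovalent palladium), the conjugated diene, and three different esters that must be told apart. The synthesis is hard for three reasons: a ten-membered ring resists direct closure, both ring double bonds must be cis, and the oxygens on C6 and C8 are both γ to C12, so the lactone could close either way. The strategy rests on the fact that C1–C6, with C15 on C4, are the carbons of a 1,2,4-trisubstituted benzene ring whose C1–C6 bond is shared with a second six-membered ring (C1, C6, C7, C8, C9, C10). Birch reduction of that tetralin leaves exactly C1=C6 and C3=C4, and cleavage of C1=C6 opens the bicycle to the ten-membered ring, with C3=C4 already ring-cis and already carrying C15.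

## Retrosynthetic reasoning

**Acyl group on O6 (44 to 43 to 36 and 41).** The last bonds formed are the C6–O acyl bond and the O–H bonds of the side-chain diol. The diol is carried as acetonide 41, so that in 36 one free hydroxyl meets one activated acid. Cutting here keeps the tertiary ester and its diol out of every enolate and organometallic step. Acid 41 goes back in three steps to bromo acid 37, whose quaternary stereocentre is never touched.

**Acetate on C15 (36 to 35 to 34).** An allylic acetate would not survive the palladium hydride step that makes the diene, so C15 travels as a silyl ether and is acetylated only afterwards. In diol 35 the primary allylic C15 hydroxyl is easily distinguished from the hindered secondary C6 hydroxyl.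

**C11=C13 (34 to 32 to 30).** The methylene carbon is cut from C11 and is brought in as an aminomethyl group (32) that is unveiled by elimination. It comes after the diene because a conjugated exocyclic methylene would not survive ozonolysis, enolate formation at C2 or palladium hydride.

**C1=C2 (30 to 29 to 27).** The C1 oxygen left by the ring cleavage is removed through dienyl triflate 29. Ketone 27 enolises toward C2, which is both α to C1 and allylic to C3=C4, so the conjugated diene appears directly. The ring-cis geometry is the less strained one in a ten-membered ring.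

**Lactone bond C12–O8 (27 to 24 to 23 to 22).** The lactone is cut to primary alcohol 24. Because O6 and O8 are both γ to C12, O6 must be blocked first (23). This is possible because in 22 the C8 oxygen is tied to C1 as a five-membered hemiketal, which O6 cannot form. Oxidative lactonisation then draws O8 out of the hemiketal and frees the C1 carbonyl exactly when it is needed.

**C6 carbinol (22 to 20).** The C6 stereocentre comes from the C6 ketone by hydride delivery to a boron chelate with the C8 hydroxyl (1,3-syn). The same hydroxyl masks C1 as the hemiketal, so one group separates the two ketones and directs the reduction.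

**Key disconnection (20, open form 19, to 18).** The C1 and C6 carbonyls are rejoined as a tetrasubstituted C1=C6 alkene. The ten-membered ring becomes hexahydronaphthalene 18 and no medium-ring closure is needed.

**Diene ring (18 to 17 to 15).** The 1,4-diene ring of 17 is the Birch product of tetralin 15. The substitution pattern forces protonation at the unsubstituted C2 and C5.

**C15, C7 and C8 (15 to 13 to 12 to 10).** C15 is attached last to the arene, in place of a chlorine that is inert through acylation, cross-coupling and hydroboration. The C7–H and C8–O bonds are formed together by hydroboration of diene 10. Syn addition across C7=C8 on the face opposite the C10 methyl gives the C7 side chain trans to the C8 hydroxyl and both centres in the correct relation to C10. Alkylating a C8 ketone at C7 was set aside, because C7 would then be an epimerisable centre with no clear bias relative to the 1,4-related C10.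

**Tetralone (10 to 8 to 7 to 5 to 4 to 1 and 2).** C7–C11 comes from Stille coupling of enol triflate 8 with 9, C6–C7 from intramolecular Friedel–Crafts acylation of 5, the C10 stereocentre from asymmetric hydrogenation of 4, and C9=C10 from a Wittig reaction of 1 with 2.

## Alternatives that were turned down

**Alternative 1:** The C4–C5 bond is cut and the diene is masked as a 3-sulfolene whose sulfone bridges C1 and C4, with C15 as a methyl ester on C4. In the forward step the C4 carbanion, stabilised by sulfone and ester and formed with Cs2CO3 at high dilution, would displace a C5 iodide to give the bridged bicycle A1; cheletropic loss of the sulfone bridge would then release the diene. In its favour, a bridged sulfolene can only open to the cis,cis-diene, so both geometries are guaranteed; on this point it is stronger than the chosen route, whose C1=C2 geometry depends on an enolate. It also carries C13 from the start. Against it, the ring closure is an intramolecular SN2 reaction that builds a quaternary carbon inside a ten-membered ring, at a primary carbon slowed by the neighbouring C6 ether oxygen. The sulfolene anion can open to a dienyl sulfinate or alkylate at its other α-carbon, and the four stereocentres must first be assembled on an open chain. The chosen route avoids any such closure by making the ring through bond cleavage, and accepts a less certain C1=C2 geometry in exchange.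

**Alternative 2:** The central C2–C3 bond of the diene is cut in the fully functionalised seco-lactone. A Z-alkenyl iodide at C2 and an alkenylstannane at C3 would be joined by copper thiophene-2-carboxylate, Cu(O2CC4H3S), or by Pd2(dba)3 with AsPh3, to give A2, which is identical with 43 of the present route. It is more convergent than the chosen route: both alkene geometries are fixed in open-chain fragments and are retained, and the product is one deprotection from 44 with no late protecting-group changes. Against it, forming the central sp2–sp2 bond of a cis,cis-diene in a ten-membered ring forces the two termini together against transannular strain, so oligomerisation, protodestannylation and reduction of the iodide compete. The palladium variant would also ionise the allylic acetate, and the seco chain with C6, C7, C8 and C10 needs a long sequence of open-chain stereocontrol. The chosen route puts its risk into a strongly driven bond cleavage and takes C3=C4 and C15 from an arene, but pays with a longer endgame.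

**Alternative 3:** The C6–C7 bond and the C11=C13 double bond are cut together. A thirteen-membered ether in which oxygen links C6 and C13, with a tributylstannyl group on C6, would undergo tin–lithium exchange with n-BuLi and a [2,3]-Wittig shift, contracting to the ten-membered alcohol A3. One step would create the C6–C7 bond, the C6 carbinol, the C7 stereocentre and the exocyclic methylene. This is more economical than the chosen route, which needs a directed reduction and a separate methylenation for the same features. Against it, the configuration at C6 and C7 depends on a transannular transition state in a ring that already contains the rigid cis,cis-diene and is hard to predict, and [1,2]-shift and simple protonation compete. The α-alkoxystannane must be made configurationally pure, and the diene and a macrocyclic ether closure still have to be solved beforehand. The chosen route sets C7 and C8 on a rigid bicycle and C6 by a 1,3-relationship of known sense.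

Key step: step 11

Assumption: the iridium catalyst in step 2 is face-selective, by analogy with closely related 4-aryl-pent-3-enoic acids; the ligand enantiomer that furnishes acid (S)-5 is the one used.

## Route

Step 1
Reactants: 1 1-(4-chlorophenyl)ethan-1-one; 2 (2-carboxyethyl)triphenylphosphonium bromide
Product: 4 (E)-4-(4-chlorophenyl)pent-3-enoic acid, via phosphonium ylide 3 (not isolated)
Conditions: 2, NaN(SiMe3)2 (2.1 equiv), THF, 0 °C; then 1, 0 °C → rt; aq. HCl; recrystallisation of the E isomer
Reagents that add atoms: none
Why: Wittig olefination with the carboxylate-bearing ylide 3 forms C9=C10 and brings in C7–C9; the E acid should predominate and is purified by crystallisation because the next step needs a single alkene isomer.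

Step 2
Reactants: 4
Product: 5 (S)-4-(4-chlorophenyl)pentanoic acid
Conditions: H2 (6 atm), [Ir(cod)(L)][B(C6H3(CF3)2)4] (1 mol %; L = chiral spiro phosphine–oxazoline SIPHOX with like axial and central configurations, as the single enantiomer that gives 5), Cs2CO3 (0.5 equiv), MeOH, rt
Reagents that add atoms: none
Why: Carboxylate-directed asymmetric hydrogenation of a β,γ-unsaturated acid; the carboxylate binds the cationic iridium centre and the P,N ligand selects the alkene face, which sets C10 (S); the aryl chloride is inert to this catalyst.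

Step 3
Reactants: 5
Product: 7 (S)-7-chloro-4-methyl-3,4-dihydronaphthalen-1(2H)-one, via acid chloride 6 (not isolated)
Conditions: (COCl)2, DMF (cat.), CH2Cl2, 0 °C → rt; then AlCl3, CH2Cl2, 0 °C
Reagents that add atoms: none
Why: Intramolecular Friedel–Crafts acylation closes the six-membered ring at C6, ortho to the alkyl chain and meta to chlorine; C10 is neither enolisable nor ionised at 0 °C and should keep its configuration.

Step 4
Reactants: 7
Product: 8 (S)-7-chloro-4-methyl-3,4-dihydronaphthalen-1-yl trifluoromethanesulfonate
Conditions: Tf2O, 2,6-di-tert-butyl-4-methylpyridine, CH2Cl2, 0 °C → rt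
Reagents that add atoms: trifluoromethanesulfonic anhydride, O=S(=O)(OS(=O)(=O)C(F)(F)F)C(F)(F)F
Why: O-Triflation of the aryl ketone, which can enolise only toward C8, gives the C7=C8 enol triflate; C10 is remote from the enolisation.

Step 5
Reactants: 8; 9 tributyl(ethenyl)stannane
Product: 10 (S)-6-chloro-4-ethenyl-1-methyl-1,2-dihydronaphthalene
Conditions: Pd(PPh3)4 (5 mol %), LiCl (3 equiv), THF, 65 °C
Reagents that add atoms: none
Why: Stille coupling attaches C11–C12 to C7; zerovalent palladium with PPh3 inserts into the alkenyl triflate far faster than into the aryl chloride, which is kept for step 8.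

Step 6
Reactants: 10
Product: 12 2-[(1S,2S,4S)-7-chloro-2-hydroxy-4-methyl-1,2,3,4-tetrahydronaphthalen-1-yl]ethan-1-ol, via bis-borane adduct 11 (not isolated)
Conditions: 9-BBN (2.6 equiv), THF, 0 → 65 °C; then NaOH (aq), H2O2, 0 °C → rt
Reagents that add atoms: hydrogen peroxide, OO
Why: Double hydroboration–oxidation: the vinyl group reacts first (boron on terminal C12), then the trisubstituted C7=C8 bond (boron on C8, away from the aryl-substituted C7). Syn addition on the face opposite the pseudoaxial C10 methyl, which is 1,3 to C8, places H on C7 and O on C8 cis to each other, so the side chain is trans to the hydroxyl and both are correctly related to C10; oxidation proceeds with retention.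

Step 7
Reactants: 12
Product: 13 (1S,2S,4S)-1-[2-(tert-butyldimethylsilyloxy)ethyl]-7-chloro-4-methyl-1,2,3,4-tetrahydronaphthalen-2-ol
Conditions: TBSCl (1.05 equiv), imidazole, CH2Cl2, −20 → 0 °C
Reagents that add atoms: tert-butyldimethylsilyl chloride, CC(C)(C)[Si](C)(C)Cl
Why: Silylation of the primary C12 hydroxyl is much faster than that of the secondary C8 hydroxyl next to the branched C7; C12 is thereby distinguished before the second primary alcohol (C15) is introduced.

Step 8
Reactants: 13; 14 potassium (acetoxymethyl)trifluoroborate
Product: 15 (1S,2S,4S)-1-[2-(tert-butyldimethylsilyloxy)ethyl]-7-(hydroxymethyl)-4-methyl-1,2,3,4-tetrahydronaphthalen-2-ol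
Conditions: Pd(dba)2 (5 mol %), RuPhos (10 mol %), Na2CO3, 1,4-dioxane/H2O (10:1), 100 °C
Reagents that add atoms: none
Why: Suzuki–Miyaura hydroxymethylation of the aryl chloride installs C15 with its oxygen; the electron-rich biaryl phosphine allows insertion into the C–Cl bond and the acetate is hydrolysed in the basic aqueous medium.

Step 9
Reactants: 15
Product: 17 (1S,2S,4S)-1-[2-(tert-butyldimethylsilyloxy)ethyl]-7-(hydroxymethyl)-4-methyl-1,2,3,4,5,8-hexahydronaphthalen-2-ol, via dilithium dialkoxide 16 (not isolated)
Conditions: n-BuLi (2.05 equiv), THF, −78 °C; then Li (10 equiv), NH3 (l), t-BuOH (8 equiv), −78 → −33 °C; isoprene; then MeOH, NH4Cl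
Reagents that add atoms: none
Why: Birch reduction of a 1,2,4-trialkylbenzene protonates the two unsubstituted para-related carbons C2 and C5 and leaves C1=C6 and C3=C4. The benzylic C15–O bond should survive because it is held as a lithium alkoxide, which cannot leave as oxide; t-BuOH is too weak an acid to protonate it, and excess lithium is destroyed before NH4Cl is added. The alkyl TBS ether is stable.

Step 10
Reactants: 17
Product: 18 (1S,2S,4S)-1-[2-(tert-butyldimethylsilyloxy)ethyl]-7-[(tert-butyldiphenylsilyloxy)methyl]-4-methyl-1,2,3,4,5,8-hexahydronaphthalen-2-ol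
Conditions: TBDPSCl (1.05 equiv), imidazole, CH2Cl2, 0 °C
Reagents that add atoms: tert-butyldiphenylsilyl chloride, CC(C)(C)[Si](Cl)(c1ccccc1)c1ccccc1
Why: The primary allylic hydroxyl is silylated selectively over the hindered C8 hydroxyl; the TBDPS ether is more robust than the primary TBS ether at C12 and inductively deactivates C3=C4 toward ozone.

Step 11
Reactants: 18
Product: 20 C1/C8 hemiketal (1-hydroxy-11-oxabicyclo[6.2.1]undec-3-en-6-one bearing 4-CH2OTBDPS; 7-CH2CH2OTBS; 10-CH3), via hydroxy-dione 19 (not isolated)
Conditions: O3/O2, CH2Cl2/MeOH (5:1), NaHCO3, Sudan Red 7B, −78 °C, to the indicator end point; then Me2S, −78 °C → rt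
Reagents that add atoms: ozone, [O-][O+]=O
Why: Ozone adds as a 1,3-dipole to the most electron-rich alkene, the tetrasubstituted C1=C6 bond. The primary ozonide cycloreverts to a ketone and a carbonyl oxide, which methanol captures as a methoxy hydroperoxide, and Me2S reduces this to the second ketone. The closest known reaction is the ozonolytic cleavage of the central double bond of 9,10-octalins and Birch-derived isotetralins to cyclodecane-1,6-diones. The ten-membered ring is formed by cutting the bond shared by two six-membered rings and not by a closure, so it carries no entropic penalty, and C3=C4 stays ring-cis. In 19 the C8 hydroxyl then adds to the C1 carbonyl in a 5-exo-trig closure to give the oxolane hemiketal 20; a closure onto C6 would need a four-membered ring. No stereocentre is created in 19, and the hemiketal carbon in 20 is fixed by the bridge, since O8 can reach C1 only from the face on which it sits at C8. The step needs attack at C1=C6 and not at C3=C4; the higher substitution, the deactivating allylic silyloxy group on C3=C4, titration to the dye end point and −78 °C secure this. NaHCO3 keeps the 1,6-dione from transannular aldol reaction and from migration of C3=C4 into conjugation.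

Step 12
Reactants: 20
Product: 22 C1/C8 hemiketal of the 6,8-syn diol (11-oxabicyclo[6.2.1]undec-3-ene-1,6-diol with the substituents of 20; C6–OH on the face of O8), via diethylboron chelate 21 (not isolated)
Conditions: Et2BOMe (1.2 equiv), THF/MeOH (4:1), −78 °C; NaBH4 (1.1 equiv), −78 °C; pH 7 buffer; repeated evaporation from MeOH
Reagents that add atoms: none
Why: Narasaka–Prasad reduction: boron links O8 and the C6 carbonyl of the open form in a six-membered chelate and external hydride attacks axially, giving the 1,3-syn diol, so C6–O lies cis to C8–O and trans to the C7 side chain. Only the chelated carbonyl is activated; C1 is masked as the hemiketal and, in the open form, is an unactivated medium-ring ketone that borohydride should not reduce at −78 °C.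

Step 13
Reactants: 22
Product: 23 6-O-TBS ether of 22
Conditions: TBSCl (1.2 equiv), imidazole, DMF, 0 °C → rt, no acid
Reagents that add atoms: tert-butyldimethylsilyl chloride, CC(C)(C)[Si](C)(C)Cl
Why: O8 is part of the hemiketal and the hemiketal hydroxyl is tertiary, so C6–OH is the only hydroxyl open to TBSCl/imidazole; blocking O6 now decides which oxygen will later close the lactone.

Step 14
Reactants: 23
Product: 24 primary alcohol (23 with C12–OH free)
Conditions: HF·pyridine, pyridine, THF, 0 °C
Reagents that add atoms: none
Why: Buffered HF·pyridine removes the primary TBS ether faster than the hindered secondary TBS ether on O6 and the TBDPS ether on C15.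

Step 15
Reactants: 24
Product: 27 trans-fused 8,12-lactone with free C1 ketone (6-O-TBS; 15-O-TBDPS; C3=C4), via hydroxy aldehyde 25 (not isolated), via lactol 26 (not isolated)
Conditions: TEMPO (0.2 equiv), PhI(OAc)2 (3 equiv), CH2Cl2, rt
Reagents that add atoms: none
Why: Oxidative lactonisation: the primary alcohol is oxidised to aldehyde 25, the C8 hydroxyl released from the hemiketal equilibrium adds to it (5-exo-trig) to give lactol 26, and this is oxidised to the γ-lactone. O6 is silylated, so only O8 can close, and the C1 carbonyl is set free.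

Step 16
Reactants: 27
Product: 29 dienyl triflate (C1–OTf; C1=C2 and C3=C4 ring-cis), via potassium dienolate 28 (not isolated)
Conditions: KN(SiMe3)2 (1.05 equiv), THF, −78 °C; then N-(5-chloropyridin-2-yl)triflimide (Comins' reagent), −78 °C
Reagents that add atoms: N-(5-chloropyridin-2-yl)-1,1,1-trifluoro-N-(trifluoromethylsulfonyl)methanesulfonamide, FC(F)(F)S(=O)(=O)N(c1ccc(Cl)cn1)S(=O)(=O)C(F)(F)F
Why: Kinetic deprotonation occurs at C2, which is α to C1, allylic to C3=C4 and less hindered than C10–H and than the lactone α-position; O-sulfonylation of the dienolate gives the conjugated dienyl triflate. The ring-cis C1=C2 geometry is expected as the less strained one in the ten-membered ring, and C10 is not deprotonated.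

Step 17
Reactants: 29
Product: 30 cis,cis-diene lactone (6-O-TBS; 15-O-TBDPS)
Conditions: Pd(OAc)2 (5 mol %), PPh3 (10 mol %), Bu3N (3 equiv), HCO2H (2 equiv), DMF, 60 °C
Reagents that add atoms: none
Why: Palladium-catalysed formate reduction of an alkenyl triflate replaces C–O by C–H with retention of geometry; the silyl ether on C15 cannot ionise, which is why the acetate is not yet in place.

Step 18
Reactants: 30
Product: 32 11-(dimethylaminomethyl) lactone (C11 epimers), via lithium enolate 31 (not isolated)
Conditions: LiN(iPr)2 (1.2 equiv), THF, −78 °C; then dimethyl(methylidene)ammonium iodide (Eschenmoser's salt), −78 → 0 °C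
Reagents that add atoms: dimethyl(methylidene)ammonium iodide, C=[N+](C)C.[I-]
Why: Mannich reaction of the lactone enolate, the only acidic site left, introduces C13; the new centre at C11 need not be controlled because it becomes sp2 in the next step.

Step 19
Reactants: 32
Product: 34 α-methylene lactone (6-O-TBS; 15-O-TBDPS), via trimethylammonium iodide 33 (not isolated)
Conditions: MeI, MeOH/CH2Cl2, rt; then NaHCO3 (aq), CH2Cl2, rt
Reagents that add atoms: none
Why: Quaternisation followed by E1cB-type elimination of trimethylamine gives the exocyclic C11=C13 bond under mild base that leaves the diene and the silyl ethers alone.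

Step 20
Reactants: 34
Product: 35 6,15-diol of the methylene lactone
Conditions: HF·pyridine, THF, 0 °C → rt
Reagents that add atoms: none
Why: Fluoride cleaves both silyl ethers; the weakly acidic medium spares the Michael acceptor and avoids the base-induced acyl shift of the lactone from O8 to the free O6.

Step 21
Reactants: 35
Product: 36 15-acetate with free C6 hydroxyl
Conditions: Ac2O (1.1 equiv), 2,4,6-collidine, CH2Cl2, −20 → 0 °C
Reagents that add atoms: acetic anhydride, CC(=O)OC(C)=O
Why: The primary allylic hydroxyl is acetylated much faster than the secondary C6 hydroxyl flanked by C7; a weak, non-nucleophilic base avoids translactonisation and conjugate addition.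

Step 22
Reactants: 37 (R)-3-bromo-2-hydroxy-2-methylpropanoic acid
Product: 39 (S)-2,3-dihydroxy-2-methylpropanoic acid, via sodium glycidate 38 (not isolated)
Conditions: NaOH (3 equiv), H2O, 80 °C; then Dowex 50W (H+ form)
Reagents that add atoms: sodium hydroxide, [Na+].[OH-]
Why: The alkoxide displaces bromide to give the glycidate, which hydroxide opens at the unsubstituted carbon; no bond to the quaternary stereocentre is broken, and the descriptor changes from R to S only through the priority rules.

Step 23
Reactants: 39
Product: 40 methyl (S)-2,2,4-trimethyl-1,3-dioxolane-4-carboxylate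
Conditions: 2,2-dimethoxypropane, MeOH, TsOH·H2O (cat.), 50 °C
Reagents that add atoms: 2,2-dimethoxypropane, COC(C)(C)OC; methanol, CO
Why: Fischer esterification and acetonide formation occur in one pot because the ketal reagent also removes the water formed.

Step 24
Reactants: 40
Product: 41 (S)-2,2,4-trimethyl-1,3-dioxolane-4-carboxylic acid
Conditions: LiOH·H2O, THF/H2O, 0 °C → rt; then NaHSO4 to pH 3, 0 °C
Reagents that add atoms: lithium hydroxide, [Li+].[OH-]
Why: Saponification of the methyl ester; there is no α-hydrogen, so the stereocentre cannot epimerise, and cold, brief acidification keeps the acetonide.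

Step 25
Reactants: 36; 41
Product: 43 acetonide of 44, via mixed anhydride 42 (not isolated)
Conditions: 41, 2,4,6-trichlorobenzoyl chloride, Et3N, toluene, rt; then 36, DMAP, toluene, rt → 40 °C
Reagents that add atoms: none
Why: Yamaguchi esterification: DMAP transfers the acyl group from the mixed anhydride to the only free hydroxyl, C6–OH; 41 has no α-hydrogen and cannot racemise.

Step 26
Reactants: 43
Product: 44 CNP0347302.1
Conditions: AcOH/H2O (4:1), 40 °C
Reagents that add atoms: none
Why: Acid-catalysed hydrolysis of the dioxolane releases the tertiary and primary hydroxyls; buffered acetic acid should leave the allylic acetate, the hindered C6 ester, the diene and the methylene lactone untouched.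

## Compound list

1 | 1-(4-chlorophenyl)ethan-1-one | CC(=O)c1ccc(Cl)cc1 | starting material
2 | (2-carboxyethyl)triphenylphosphonium bromide | OC(=O)CC[P+](c1ccccc1)(c1ccccc1)c1ccccc1.[Br-] | starting material
3 | sodium 3-(triphenyl-λ5-phosphanylidene)propanoate (ylide) | [Na+].[O-]C(=O)CC=P(c1ccccc1)(c1ccccc1)c1ccccc1 | intermediate
4 | (E)-4-(4-chlorophenyl)pent-3-enoic acid | C/C(=C\CC(=O)O)c1ccc(Cl)cc1 | intermediate
5 | (S)-4-(4-chlorophenyl)pentanoic acid | C[C@@H](CCC(=O)O)c1ccc(Cl)cc1 | intermediate
6 | (S)-4-(4-chlorophenyl)pentanoyl chloride | C[C@@H](CCC(=O)Cl)c1ccc(Cl)cc1 | intermediate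
7 | (S)-7-chloro-4-methyl-3,4-dihydronaphthalen-1(2H)-one | C[C@H]1CCC(=O)c2cc(Cl)ccc21 | intermediate
8 | (S)-7-chloro-4-methyl-3,4-dihydronaphthalen-1-yl trifluoromethanesulfonate | C[C@H]1CC=C(OS(=O)(=O)C(F)(F)F)c2cc(Cl)ccc21 | intermediate
9 | tributyl(ethenyl)stannane | C=C[Sn](CCCC)(CCCC)CCCC | starting material
10 | (S)-6-chloro-4-ethenyl-1-methyl-1,2-dihydronaphthalene | C[C@H]1CC=C(C=C)c2cc(Cl)ccc21 | intermediate
11 | bis(9-borabicyclo[3.3.1]nonan-9-yl) adduct of 10 (boron on C8 and C12; H on C7 cis to boron on C8) | C[C@H]1C[C@H](B2C3CCCC2CCC3)[C@@H](CCB2C3CCCC2CCC3)c2cc(Cl)ccc21 | intermediate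
12 | 2-[(1S,2S,4S)-7-chloro-2-hydroxy-4-methyl-1,2,3,4-tetrahydronaphthalen-1-yl]ethan-1-ol | C[C@H]1C[C@H](O)[C@@H](CCO)c2cc(Cl)ccc21 | intermediate
13 | (1S,2S,4S)-1-[2-(tert-butyldimethylsilyloxy)ethyl]-7-chloro-4-methyl-1,2,3,4-tetrahydronaphthalen-2-ol | C[C@H]1C[C@H](O)[C@@H](CCO[Si](C)(C)C(C)(C)C)c2cc(Cl)ccc21 | intermediate
14 | potassium (acetoxymethyl)trifluoroborate | [K+].CC(=O)OC[B-](F)(F)F | starting material
15 | (1S,2S,4S)-1-[2-(tert-butyldimethylsilyloxy)ethyl]-7-(hydroxymethyl)-4-methyl-1,2,3,4-tetrahydronaphthalen-2-ol | C[C@H]1C[C@H](O)[C@@H](CCO[Si](C)(C)C(C)(C)C)c2cc(CO)ccc21 | intermediate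
16 | dilithium dialkoxide of 15 | [Li+].[Li+].C[C@H]1C[C@H]([O-])[C@@H](CCO[Si](C)(C)C(C)(C)C)c2cc(C[O-])ccc21 | intermediate
17 | (1S,2S,4S)-1-[2-(tert-butyldimethylsilyloxy)ethyl]-7-(hydroxymethyl)-4-methyl-1,2,3,4,5,8-hexahydronaphthalen-2-ol | C[C@H]1C[C@H](O)[C@@H](CCO[Si](C)(C)C(C)(C)C)C2=C1CC=C(CO)C2 | intermediate
18 | (1S,2S,4S)-1-[2-(tert-butyldimethylsilyloxy)ethyl]-7-[(tert-butyldiphenylsilyloxy)methyl]-4-methyl-1,2,3,4,5,8-hexahydronaphthalen-2-ol | C[C@H]1C[C@H](O)[C@@H](CCO[Si](C)(C)C(C)(C)C)C2=C1CC=C(CO[Si](c3ccccc3)(c4ccccc4)C(C)(C)C)C2 | intermediate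
19 | ten-membered hydroxy-dione: 8-hydroxycyclodec-3-ene-1,6-dione, C3=C4 ring-cis, CH2OTBDPS on C4, CH2CH2OTBS on C7, CH3 on C10 (C7, C8, C10 as in 44) | O[C@H]1C[C@H](C)C(=O)C/C=C(/CO[Si](c2ccccc2)(c3ccccc3)C(C)(C)C)CC(=O)[C@@H]1CCO[Si](C)(C)C(C)(C)C | intermediate
20 | C1/C8 hemiketal of 19: 1-hydroxy-11-oxabicyclo[6.2.1]undec-3-en-6-one with the same substituents | C[C@H]1C[C@@H]2O[C@@]1(O)C/C=C(/CO[Si](c3ccccc3)(c4ccccc4)C(C)(C)C)CC(=O)[C@@H]2CCO[Si](C)(C)C(C)(C)C | intermediate
21 | O8-diethylborinate of 19, boron chelated to the C6 carbonyl | CCB(CC)O[C@H]1C[C@H](C)C(=O)C/C=C(/CO[Si](c2ccccc2)(c3ccccc3)C(C)(C)C)CC(=O)[C@@H]1CCO[Si](C)(C)C(C)(C)C | intermediate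
22 | 6,8-syn diol as its C1/C8 hemiketal (C6–OH on the face of O8) | C[C@H]1C[C@@H]2O[C@@]1(O)C/C=C(/CO[Si](c3ccccc3)(c4ccccc4)C(C)(C)C)C[C@@H](O)[C@@H]2CCO[Si](C)(C)C(C)(C)C | intermediate
23 | 6-O-TBS ether of 22 | C[C@H]1C[C@@H]2O[C@@]1(O)C/C=C(/CO[Si](c3ccccc3)(c4ccccc4)C(C)(C)C)C[C@@H](O[Si](C)(C)C(C)(C)C)[C@@H]2CCO[Si](C)(C)C(C)(C)C | intermediate
24 | primary alcohol: 23 with C12–OH free | C[C@H]1C[C@@H]2O[C@@]1(O)C/C=C(/CO[Si](c3ccccc3)(c4ccccc4)C(C)(C)C)C[C@@H](O[Si](C)(C)C(C)(C)C)[C@@H]2CCO | intermediate
25 | C12 aldehyde of 24 (hemiketal form) | C[C@H]1C[C@@H]2O[C@@]1(O)C/C=C(/CO[Si](c3ccccc3)(c4ccccc4)C(C)(C)C)C[C@@H](O[Si](C)(C)C(C)(C)C)[C@@H]2CC=O | intermediate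
26 | lactol: C12 hemiacetal on O8 with free C1 ketone (anomers) | C1C(O)O[C@H]2C[C@H](C)C(=O)C/C=C(/CO[Si](c3ccccc3)(c4ccccc4)C(C)(C)C)C[C@@H](O[Si](C)(C)C(C)(C)C)[C@H]12 | intermediate
27 | trans-fused 8,12-lactone with C1 ketone, ring-cis C3=C4, 6-O-TBS and 15-O-TBDPS (C6, C7, C8, C10 as in 44) | C1C(=O)O[C@H]2C[C@H](C)C(=O)C/C=C(/CO[Si](c3ccccc3)(c4ccccc4)C(C)(C)C)C[C@@H](O[Si](C)(C)C(C)(C)C)[C@H]12 | intermediate
28 | potassium C1 dienolate of 27 | [K+].C1C(=O)O[C@H]2C[C@H](C)/C([O-])=C\C=C(\CO[Si](c3ccccc3)(c4ccccc4)C(C)(C)C)C[C@@H](O[Si](C)(C)C(C)(C)C)[C@H]12 | intermediate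
29 | dienyl triflate: C1–OTf, C1=C2 and C3=C4 ring-cis | C1C(=O)O[C@H]2C[C@H](C)/C(OS(=O)(=O)C(F)(F)F)=C\C=C(\CO[Si](c3ccccc3)(c4ccccc4)C(C)(C)C)C[C@@H](O[Si](C)(C)C(C)(C)C)[C@H]12 | intermediate
30 | cis,cis-diene lactone with 6-O-TBS and 15-O-TBDPS (C11 = CH2) | C1C(=O)O[C@H]2C[C@H](C)/C=C\C=C(\CO[Si](c3ccccc3)(c4ccccc4)C(C)(C)C)C[C@@H](O[Si](C)(C)C(C)(C)C)[C@H]12 | intermediate
31 | lithium enolate of 30 | [Li+].C1=C([O-])O[C@H]2C[C@H](C)/C=C\C=C(\CO[Si](c3ccccc3)(c4ccccc4)C(C)(C)C)C[C@@H](O[Si](C)(C)C(C)(C)C)[C@H]12 | intermediate
32 | 11-(dimethylaminomethyl) lactone (C11 epimers; centre erased in step 19) | CN(C)CC1C(=O)O[C@H]2C[C@H](C)/C=C\C=C(\CO[Si](c3ccccc3)(c4ccccc4)C(C)(C)C)C[C@@H](O[Si](C)(C)C(C)(C)C)[C@H]12 | intermediate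
33 | trimethylammonium iodide of 32 | C[N+](C)(C)CC1C(=O)O[C@H]2C[C@H](C)/C=C\C=C(\CO[Si](c3ccccc3)(c4ccccc4)C(C)(C)C)C[C@@H](O[Si](C)(C)C(C)(C)C)[C@H]12.[I-] | intermediate
34 | α-methylene lactone with 6-O-TBS and 15-O-TBDPS | C=C1C(=O)O[C@H]2C[C@H](C)/C=C\C=C(\CO[Si](c3ccccc3)(c4ccccc4)C(C)(C)C)C[C@@H](O[Si](C)(C)C(C)(C)C)[C@H]12 | intermediate
35 | 6,15-diol of the α-methylene lactone | C=C1C(=O)O[C@H]2C[C@H](C)/C=C\C=C(\CO)C[C@@H](O)[C@H]12 | intermediate
36 | 15-acetate with free C6 hydroxyl | C=C1C(=O)O[C@H]2C[C@H](C)/C=C\C=C(\COC(C)=O)C[C@@H](O)[C@H]12 | intermediate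
37 | (R)-3-bromo-2-hydroxy-2-methylpropanoic acid | OC(=O)[C@@](C)(O)CBr | starting material
38 | sodium (S)-2-methyloxirane-2-carboxylate | [Na+].[O-]C(=O)[C@@]1(C)OC1 | intermediate
39 | (S)-2,3-dihydroxy-2-methylpropanoic acid | OC(=O)[C@@](C)(O)CO | intermediate
40 | methyl (S)-2,2,4-trimethyl-1,3-dioxolane-4-carboxylate | COC(=O)[C@@]1(C)OC(C)(C)OC1 | intermediate
41 | (S)-2,2,4-trimethyl-1,3-dioxolane-4-carboxylic acid | OC(=O)[C@@]1(C)OC(C)(C)OC1 | intermediate
42 | mixed anhydride of 41 with 2,4,6-trichlorobenzoic acid | O=C(OC(=O)[C@@]1(C)OC(C)(C)OC1)c1c(Cl)cc(Cl)cc1Cl | intermediate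
43 | acetonide of 44 | C=C1C(=O)O[C@H]2C[C@H](C)/C=C\C=C(\COC(C)=O)C[C@@H](OC(=O)[C@@]3(C)OC(C)(C)OC3)[C@H]12 | intermediate
44 | CNP0347302.1: (6R,7R,8S,10S)-configured 8,12-lactone with 15-acetate and 6-O-[(S)-2,3-dihydroxy-2-methylpropanoyl] | C=C1C(=O)O[C@H]2C[C@H](C)/C=C\C=C(\COC(C)=O)C[C@@H](OC(=O)[C@@](C)(O)CO)[C@H]12 | target

## Step count and least certain steps

Total step count: 26. Longest linear sequence: 23 steps (steps 1–21, 25 and 26); steps 22–24 are the three-step branch to acid 41.

**Step 11 (key step).** The likely failures are competing ozone attack at C3=C4 once C1=C6 is nearly consumed, oxidative aromatisation of the 1,4-diene ring, and transannular aldol reaction of the 1,6-dione before the hemiketal forms. All come from the small reactivity gap between the two alkenes and the lability of a β,γ-unsaturated 1,6-dione. The fallback sets out from 18. Epoxidation with mCPBA (1.0 equiv, NaHCO3, CH2Cl2, −20 °C) is selective for the tetrasubstituted alkene and should occur on the face of the C8 hydroxyl, away from the C7 and C10 substituents, to give the 1,6-epoxide F1. H5IO6 in wet THF then opens and cleaves the epoxide to 19, which closes to 20, where the route is rejoined.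

**Step 6.** The risk is poor facial selectivity in the second hydroboration if the C10 methyl is not pseudoaxial in the reacting conformer, which would give the C7/C8 diastereomer pair. The fallback sets out from 10. One equivalent of 9-BBN at 0 °C hydroborates only the vinyl group, and oxidation gives the homoallylic alcohol 2-[(4S)-7-chloro-4-methyl-3,4-dihydronaphthalen-1-yl]ethan-1-ol F2. Silylation (TBSCl, imidazole) gives its TBS ether F3. The ring alkene is then hydroborated under reagent control with the enantiomer of monoisopinocampheylborane (IpcBH2) matched to the required face and oxidised, which returns to 13.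

**Step 9.** The risk is hydrogenolysis of the benzylic C15–O bond if the alkoxide is protonated while solvated electrons are present, or incomplete reduction of the electron-rich trialkylarene. The fallback sets out from 13. Kumada coupling with (isopropoxydimethylsilyl)methylmagnesium chloride and NiCl2(dppp) gives the benzylsilane F4, whose C–Si bond is not cleaved by lithium in ammonia. Birch reduction under the conditions of step 9 gives the allylsilane F5. Tamao–Fleming oxidation (KF, KHCO3, H2O2, MeOH/THF) converts C–Si into C–OH without allylic shift and returns to 17.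

**Step 12.** The risk is loss of chemoselectivity (hydride attack at C1 if the open form is long-lived) or erosion of the syn preference because the boron chelate is part of a medium ring. The fallback sets out from 20. Me4NBH(OAc)3 (AcOH/MeCN, −20 °C) delivers hydride only intramolecularly from O8 and so cannot reach C1; it gives the 6,8-anti diol hemiketal F6, the C6 epimer of 22. Mitsunobu inversion at C6 with 4-nitrobenzoic acid (PPh3, diisopropyl azodicarboxylate) gives the 6-O-(4-nitrobenzoyl) hemiketal F7 with the configuration of 44. Methanolysis (K2CO3, MeOH) returns to 22.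

**Step 13.** The risk is incomplete differentiation of O6 and O8, either by silylation of the open-form C8 hydroxyl or by acid-triggered closure of O6 and O8 onto C1 to an internal bicyclic ketal, since the hemiketal is an equilibrium species. The fallback sets out from 20 and locks O8 before C6 is reduced. PPTS in MeOH gives the bridged methyl ketal ketone F8. Chelation-controlled reduction (Zn(BH4)2, Et2O, −20 °C) gives the C6 alcohol F9; should the C6 epimer form instead, the Mitsunobu inversion described for step 12 applies. Silylation (TBSCl, imidazole) gives the 6-O-TBS ketal F10. AcOH/THF/H2O then hydrolyses the methyl ketal and the primary TBS ether together and returns to 24.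

**Step 16.** The risk is formation of the ring-trans C1=C2 isomer under kinetic control, or enolisation toward C10 with loss of its configuration. The fallback sets out from 27. TBSOTf and Et3N (CH2Cl2, 0 °C → rt) under equilibrating conditions give the thermodynamically preferred conjugated silyl dienol ether F11. Fluoride-triggered exchange with nonafluorobutanesulfonyl fluoride (CsF, THF) converts it with retention into the dienyl nonaflate F12. The palladium/formate reduction of step 17 then returns to 30.

## Further compounds

F1 | step 11 | 1,6-epoxide of 18 (oxygen on the face of the C8 hydroxyl) | C[C@H]1C[C@H](O)[C@@H](CCO[Si](C)(C)C(C)(C)C)[C@]23O[C@]12CC=C(CO[Si](c4ccccc4)(c5ccccc5)C(C)(C)C)C3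
F2 | step 6 | 2-[(4S)-7-chloro-4-methyl-3,4-dihydronaphthalen-1-yl]ethan-1-ol | C[C@H]1CC=C(CCO)c2cc(Cl)ccc21
F3 | step 6 | TBS ether of F2 | C[C@H]1CC=C(CCO[Si](C)(C)C(C)(C)C)c2cc(Cl)ccc21
F4 | step 9 | benzylsilane: 13 with CH2Si(CH3)2(OiPr) in place of chlorine | C[C@H]1C[C@H](O)[C@@H](CCO[Si](C)(C)C(C)(C)C)c2cc(C[Si](C)(C)OC(C)C)ccc21
F5 | step 9 | Birch product of F4 (allylsilane; 1,2,3,4,5,8-hexahydronaphthalene) | C[C@H]1C[C@H](O)[C@@H](CCO[Si](C)(C)C(C)(C)C)C2=C1CC=C(C[Si](C)(C)OC(C)C)C2
F6 | step 12 | 6,8-anti diol hemiketal (C6 epimer of 22) | C[C@H]1C[C@@H]2O[C@@]1(O)C/C=C(/CO[Si](c3ccccc3)(c4ccccc4)C(C)(C)C)C[C@H](O)[C@@H]2CCO[Si](C)(C)C(C)(C)C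
F7 | step 12 | 6-O-(4-nitrobenzoyl) derivative of 22 | C[C@H]1C[C@@H]2O[C@@]1(O)C/C=C(/CO[Si](c3ccccc3)(c4ccccc4)C(C)(C)C)C[C@@H](OC(=O)c5ccc(cc5)[N+](=O)[O-])[C@@H]2CCO[Si](C)(C)C(C)(C)C
F8 | step 13 | bridged methyl ketal of 20 (C1–OCH3; C6 ketone) | C[C@H]1C[C@@H]2O[C@@]1(OC)C/C=C(/CO[Si](c3ccccc3)(c4ccccc4)C(C)(C)C)CC(=O)[C@@H]2CCO[Si](C)(C)C(C)(C)C
F9 | step 13 | C6 alcohol of F8 (C6–OH on the face of O8) | C[C@H]1C[C@@H]2O[C@@]1(OC)C/C=C(/CO[Si](c3ccccc3)(c4ccccc4)C(C)(C)C)C[C@@H](O)[C@@H]2CCO[Si](C)(C)C(C)(C)C
F10 | step 13 | 6-O-TBS ether of F9 | C[C@H]1C[C@@H]2O[C@@]1(OC)C/C=C(/CO[Si](c3ccccc3)(c4ccccc4)C(C)(C)C)C[C@@H](O[Si](C)(C)C(C)(C)C)[C@@H]2CCO[Si](C)(C)C(C)(C)C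
F11 | step 16 | TBS dienol ether of 27 (C1–OTBS; C1=C2 ring-cis) | C1C(=O)O[C@H]2C[C@H](C)/C(O[Si](C)(C)C(C)(C)C)=C\C=C(\CO[Si](c3ccccc3)(c4ccccc4)C(C)(C)C)C[C@@H](O[Si](C)(C)C(C)(C)C)[C@H]12
F12 | step 16 | dienyl nonaflate (C1–OSO2C4F9) | C1C(=O)O[C@H]2C[C@H](C)/C(OS(=O)(=O)C(F)(F)C(F)(F)C(F)(F)C(F)(F)F)=C\C=C(\CO[Si](c3ccccc3)(c4ccccc4)C(C)(C)C)C[C@@H](O[Si](C)(C)C(C)(C)C)[C@H]12
A1 | alternative 1 | 11-thiabicyclo[6.2.1]undec-9-ene 11,11-dioxide containing the ten-membered carbocycle | O=S1(=O)[C@H]2C=C[C@]1(C(=O)OC)C[C@@H](OCc3ccc(OC)cc3)[C@H](C(=C)CO[Si](C)(C)C(C)(C)C)[C@@H](O[Si](C)(C)C(C)(C)C)C[C@@H]2C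
A2 | alternative 2 | acetonide of the target (identical with 43) | C=C1C(=O)O[C@H]2C[C@H](C)/C=C\C=C(\COC(C)=O)C[C@@H](OC(=O)[C@@]3(C)OC(C)(C)OC3)[C@H]12
A3 | alternative 3 | ten-membered C6 alcohol with the 2-propenyl unit on C7 | C=C(CO[Si](C)(C)C(C)(C)C)[C@@H]1[C@@H](O[Si](C)(C)C(C)(C)C)C[C@H](C)/C=C\C=C(\COCc2ccc(OC)cc2)C[C@H]1O
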